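# Synthesis plan for 2,3,6-tribromo-1H-indole (9)

## The problem

Compound 9 is an unadorned indole. A benzene ring is fused across C3a–C7a to a pyrrole ring, there is no carbon substituent, and bromine sits at C2, C3 and C6. There is no stereocentre, so no configuration has to be set, relayed or protected, and the task is one of position and timing.

- **Position.** Electrophilic bromination of an indole goes to C3, then to C2. It reaches the benzene ring only afterwards, without a clean choice between C5 and C6. C6–Br must therefore come in with the benzene building block, in a fixed relation to the ring-fusion atoms.
- **Timing.** N–H indoles with halogen at C2, or at C2 and C3, are sensitive to acid, light and air and hydrolyse at C2 back to the lactam level. These two bromines have to arrive last, under near-neutral conditions.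
- **Fragile bonds.** Every C–Br bond, once present, rules out hydrogenolysis, dissolving metals, alkyllithium reagents and zerovalent palladium. This narrows the choice of reductions and unmasking steps.
- **Stand-in for C2.** C2 needs a robust placeholder that can be exchanged for bromine in one operation, and a lactam carbonyl serves.
- **Enabling feature.** C6 lies para to C3a and meta to C7a. A benzene ring with bromine para to a CH2–C(=O)–N side chain has two equivalent ortho C–H positions, and either can become C7a. Closing N1 onto the ring can therefore give only one product.

## Retrosynthesis

**C3–Br (9 ⇒ 8).** The bromine at C3 is removed first, leading to 2,6-dibromo-1H-indole 8. C3 is the most nucleophilic carbon of an indole and the only free pyrrole carbon in 8, so the forward step needs no directing device. Removing C2–Br last instead would require N-protection and C2 metalation next to two other C–Br bonds. The precursor has one halogen fewer. The forward reaction must deliver exactly one bromonium equivalent from a neutral N-bromoimide, cold and in the dark.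

**C2–Br to C2=O (8 ⇒ 7).** The C2–Br bond is traced back to the lactam carbonyl of 6-bromoindolin-2-one 7. An oxygen placeholder is exchanged for bromine in a single deoxybromination that also aromatises the five-membered ring. A carbon placeholder at C2 would have to be hydrolysed and then expelled. Compound 7 is a stable, storable solid, unlike 8. The forward reaction must activate the lactam oxygen with a phosphoryl bromide while keeping the acid set free away from the product.

**N–H to N–OMe (7 ⇒ 6).** The N–H of 7 is exchanged for the N–OMe group of 6-bromo-1-methoxyindolin-2-one 6. No skeletal bond is cut. The methoxy group is what makes the amide nitrogen oxidisable to a stabilised cation in the step before. It is the smallest group that does so and leaves only methanol on removal. The forward N–O cleavage must spare C6–Br, which points to a zerovalent molybdenum carbonyl rather than catalytic hydrogenation.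

**N1–C7a (6 ⇒ 4, through ion 5).** This is the ring-opening cut, and it leads to the open-chain 2-(4-bromophenyl)-N-methoxyacetamide 4.
- Cutting C3–C3a instead would need a Friedel–Crafts closure on an anilide with bromine meta to nitrogen. Two different ortho positions would then give 4- and 6-bromo products.
- Cutting N1–C2 would be a safe lactamisation, but it only postpones the question of how nitrogen is placed ortho to the side chain.
- The N1–C7a cut answers that question directly, and the symmetry of the para-substituted ring removes any regiochemical choice.

The precursor has one ring fewer and is an ordinary amide. The forward reaction must turn nitrogen into the electrophile 5 and let it substitute a mildly deactivated ring faster than it is consumed otherwise.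

**Amide C–N (4 ⇒ 1 + 2, through 3).** The acyl–nitrogen bond of 4 is cut to 4-bromophenylacetic acid 1 and O-methylhydroxylamine hydrochloride 2, joined through the acid chloride 3. Both are cheap articles of commerce, and 1 already carries C6–Br, C3, C2 and the whole benzene ring. Nothing beyond a standard acylation is required.

## Roads not taken

**Alternative 1:** This cut runs through both rings. C3a–C7a and C6–C7 are broken, which unravels the bicycle to the acyclic methyl [(5E)-6-bromohex-5-en-3-yn-1-yl](ethynyl)carbamate A1. In A1 a terminal ynamide is tied by a two-carbon chain to a bromovinyl alkyne.
- *Forward step.* On heating, the ynamide serves as the two-carbon partner of the enyne in an intramolecular [4+2] cycloaddition. The strained cyclic allene formed first shifts a hydrogen and gives methyl 6-bromoindoline-1-carboxylate A2.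
- *Merits.* Two rings and two C–C bonds form in one operation, and the bromine position is fixed by the alkene terminus. This logic is valuable for crowded benzene rings that cannot be bought.
- *Weak points for 9.* The benzene ring of 9 has one substituent and is available ready-made in 1, so building it from acyclic carbon brings no return. A1 needs an N-alkynylation, the unmasking of a protected alkyne and a separate bromoenyne synthesis. Its terminal ynamide and vinyl bromide must both survive prolonged heating. In the cyclic allene the sp3 carbon carries both hydrogen and bromine, so loss or migration of bromine can compete with the hydrogen shift. A2 is also far from 9, needing dehydrogenation of the indoline, two brominations and carbamate cleavage.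
- *Comparison.* In bonds formed per step this road is clearly superior. The chosen plan offers a five-step total from two bulk chemicals, and its ring closure delivers C2 already at the oxidation level needed for bromine exchange.

**Alternative 2:** Here N1–C2 and C3–Br are cut together, leading to N-[5-bromo-2-(bromoethynyl)phenyl]-4-methylbenzenesulfonamide A3.
- *Forward step.* N-bromosuccinimide activates the triple bond and the sulfonamide nitrogen attacks the bromine-bearing carbon in a 5-endo-dig closure. The product is 2,3,6-tribromo-1-tosyl-1H-indole A4, one detosylation from 9.
- *Merits.* Both pyrrole bromines are placed without brominating an indole. The labile dihalopyrrole unit stays N-protected until the last step. The step count is about the same as here, since A3 needs a chemoselective Sonogashira coupling, tosylation and bromodesilylation.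
- *Weak points.* A 1-bromoalkyne is a poorer π-donor than the alkyl- or aryl-substituted alkynes on which halocyclisations of this kind are established. The aryl group stabilises positive charge at the carbon that becomes C3, whereas nitrogen must attack C2. N-bromination of the sulfonamide and plain addition of bromine across the triple bond compete. The key step would thus go beyond known substrate scope. Making A3 also needs a palladium coupling beside an aryl bromide. The final detosylation is limited to hydrolytic or nucleophilic methods, because reductive ones would strip bromine.
- *Comparison.* This road is better at protecting the sensitive end of the molecule and never handles an N–H 2-bromoindole. The chosen plan counters that each of its steps is a reaction type already shown on its own substrate class, and that no palladium meets a C–Br bond.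

**Alternative 3:** The C2=C3 double bond is cut, giving ethyl 2-[(5-bromo-2-formylphenyl)amino]-2-oxoacetate A5.
- *Forward step.* Low-valent titanium from TiCl3 and zinc dust couples the aldehyde carbon with the amide carbonyl of the oxamate in a McMurry-type oxo-amide coupling. This forms ethyl 6-bromo-1H-indole-2-carboxylate A6.
- *Merits.* The coupling is a dependable, non-acidic ring closure. Five-membered ring formation selects the amide over the ester carbonyl. A6 is a stable indole at the aromatic level, and no N–O cleavage is needed.
- *Weak points for 9.* The ester carbon at C2 does not belong to the target. It must be saponified and expelled by bromodecarboxylation at C2, a position less prone to ipso attack than C3, and C3 must be brominated as well. The ortho-aminobenzaldehyde behind A5 self-condenses readily and takes steps of its own. A large excess of reducing metal acts in the presence of an aryl bromide.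
- *Comparison.* The ring closure is at least as reliable as the one chosen here. The chosen plan offers an oxygen placeholder that is exchanged for bromine in one step, no discarded carbon, and one or two steps fewer overall.

Key step: step 2

Remark on the chemistry: ion 5 is written as a free cation in its oxygen-stabilised resonance form with trifluoroacetate as counter-ion. An iodine-bound nitrenoid reacting in the same sense would give the same product.

## Route

Step 1
Reactants: 1 4-bromophenylacetic acid; 2 O-methylhydroxylamine hydrochloride
Product: 4 2-(4-bromophenyl)-N-methoxyacetamide, via 4-bromophenylacetyl chloride 3 (not isolated)
Conditions: (COCl)2 (1.2 equiv), DMF (cat.), CH2Cl2, 0 °C → rt, evaporate; then 2 (1.2 equiv), K2CO3 (3 equiv), EtOAc/H2O (2:1), 0 °C → rt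
Reagents that add atoms: oxalyl chloride, ClC(=O)C(=O)Cl (gives the chlorine of 3; none of its atoms stays in 4)
Why: Acid chloride formation under Vilsmeier-type catalysis followed by a Schotten–Baumann acylation; the α-effect nitrogen of methoxyamine takes up 3 faster than water does in the two-phase medium. The aryl bromide is a spectator, and a slight excess of 2 holds back double acylation.

Step 2
Reactants: 4 2-(4-bromophenyl)-N-methoxyacetamide
Product: 6 6-bromo-1-methoxyindolin-2-one, via acylnitrenium ion 5 (not isolated)
Conditions: PhI(OCOCF3)2 (1.1 equiv, added slowly), CF3CO2H (2 equiv), CH2Cl2 (0.05 M), 0 °C → rt
Reagents that add atoms: none
Why: The amide N–H of 4 exchanges for a trifluoroacetate ligand at trivalent iodine, and departure of iodobenzene leaves the acylnitrenium ion 5, whose electron-deficient nitrogen is stabilised by the lone pair of the methoxy oxygen. Ion 5 attacks an ortho carbon of the ring, and the resulting arenium ion loses its proton to trifluoroacetate, so N1–C7a is formed and the aromatic ring is restored. The closest known reaction type is the hypervalent iodine cyclisation of N-methoxy arylacetamides to 1-methoxyoxindoles, an intramolecular electrophilic aromatic amidation. The one ring formed closes as a five-membered lactam by ortho participation of the arene (Ar2-5 mode); the ipso (Ar1-4) mode would give a strained spiro four-membered lactam, and the one-carbon tether allows no larger ring. No stereocentre is created. The step needs site selectivity, which the substrate secures by symmetry, since both ortho carbons are identical and either becomes C7a with bromine at C6. Bromine is meta to the attacked carbon and so slows the attack only inductively, while it occupies the para position that would be most open to intermolecular N-arylation, which dilution suppresses further. The step also needs chemoselectivity against further oxidation at the C3 methylene of 6, secured by using barely more than one equivalent of oxidant, a low temperature and a non-nucleophilic acidic medium.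

Step 3
Reactants: 6 6-bromo-1-methoxyindolin-2-one
Product: 7 6-bromoindolin-2-one
Conditions: Mo(CO)6 (1.2 equiv), MeCN/H2O (15:1), degassed, reflux
Reagents that add atoms: none
Why: Reductive N–O cleavage of an N-alkoxy lactam by zerovalent molybdenum, which inserts into the weak N–O bond and is then protonolysed by water, a known way to unmask N-methoxy lactams. No hydrogen over palladium, hydride or dissolving metal is involved, so C6–Br should stay, and degassing protects the C3 methylene from autoxidation.

Step 4
Reactants: 7 6-bromoindolin-2-one
Product: 8 2,6-dibromo-1H-indole
Conditions: POBr3 (2 equiv), imidazole (1.2 equiv), ClCH2CH2Cl, 80 °C; ice/aq NaHCO3 quench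
Reagents that add atoms: phosphoryl bromide, BrP(Br)(Br)=O
Why: Deoxybromination of a lactam, known for turning oxindoles into 2-bromoindoles: the lactam oxygen is phosphorylated, bromide replaces the phosphate at C2 by addition–elimination, and loss of a C3 proton aromatises the ring. Imidazole buffers the acid that would otherwise oligomerise the product. Compound 8 should be passed quickly through base-washed silica and used the same day.

Step 5
Reactants: 8 2,6-dibromo-1H-indole
Product: 9 2,3,6-tribromo-1H-indole
Conditions: NBS (1.0 equiv, recrystallised), THF, −78 → 0 °C, dark, argon
Reagents that add atoms: N-bromosuccinimide, BrN1C(=O)CCC1=O
Why: Electrophilic aromatic bromination at C3, the most nucleophilic position of an indole and the only free pyrrole carbon of 8; N-bromosuccinimide on 2-haloindoles is a known entry to 2,3-dihaloindoles. The benzene ring is deactivated by C6–Br, so one equivalent at low temperature should stop at 9, and the neutral by-product keeps acid away from the product.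

## Compound list

1 | 4-bromophenylacetic acid | OC(=O)Cc1ccc(Br)cc1 | starting material
2 | O-methylhydroxylamine hydrochloride | CON.Cl | starting material
3 | 4-bromophenylacetyl chloride | ClC(=O)Cc1ccc(Br)cc1 | intermediate
4 | 2-(4-bromophenyl)-N-methoxyacetamide | CONC(=O)Cc1ccc(Br)cc1 | intermediate
5 | N-[(4-bromophenyl)acetyl]-N-methoxynitrenium trifluoroacetate (oxygen-stabilised resonance form) | C[O+]=NC(=O)Cc1ccc(Br)cc1.[O-]C(=O)C(F)(F)F | intermediate
6 | 6-bromo-1-methoxyindolin-2-one | CON1C(=O)Cc2ccc(Br)cc12 | intermediate
7 | 6-bromoindolin-2-one | O=C1Cc2ccc(Br)cc2N1 | intermediate
8 | 2,6-dibromo-1H-indole | Brc1ccc2cc(Br)[nH]c2c1 | intermediate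
9 | 2,3,6-tribromo-1H-indole | Brc1ccc2c(Br)c(Br)[nH]c2c1 | target

## Step count and least certain steps

Total step count: 5. Longest linear sequence: 5 steps, from 1 to 9.

**Step 2 (key step).**
- *Risk.* The inductive pull of bromine slows the ring closure. The electrophilic nitrogen may then be consumed in other ways: capture by trifluoroacetate, attack on a second molecule, or continued oxidation at the C3 methylene once product is present.
- *Fallback.* It sets out from 4 and returns at 6, and it activates the ring carbon instead of the nitrogen. Catalytic Pd(OAc)2 with CuCl2 and AgOAc in ClCH2CH2Cl at about 100 °C binds the deprotonated CONHOMe group. It palladates the ortho C–H through a six-membered palladacycle by concerted metalation–deprotonation, a process that does not suffer from an electron-poor ring. After oxidation it forms N1–C7a by reductive elimination. This is the known directed C–H lactamisation of N-methoxyamides. Palladium stays divalent or higher throughout, so oxidative addition into C–Br is not expected. The same bond and ring are formed, and no compound outside the list arises (entry F0).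

**Step 4.**
- *Risk.* The product may be lost after it forms. Causes are acid-triggered oligomerisation of the electron-rich N–H 2-bromoindole at 80 °C and hydrolysis at C2 back to the lactam level during the aqueous quench. Its poor shelf life adds to this.
- *Fallback.* It sets out from 7 and returns at 9, and it avoids 8 by keeping an acceptor at C3 while C2–Br is installed.
  1. Vilsmeier–Haack bromoformylation of 7 (POBr3, DMF, CH2Cl2, 0 °C to reflux, then aqueous hydrolysis) should give the robust 2,6-dibromo-1H-indole-3-carbaldehyde F1.
  2. Pinnick oxidation (NaClO2, NaH2PO4, 2-methyl-2-butene, t-BuOH/THF/H2O) should give 2,6-dibromo-1H-indole-3-carboxylic acid F2.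
  3. N-bromosuccinimide in DMF at room temperature should replace the carboxyl group by ipso attack at C3 and loss of carbon dioxide, giving 9.

  The sequence is then six steps long.

**Step 5.**
- *Risk.* Over-reaction of the N–H indole is the main danger. A second bromonium transfer at C3 would lead to the non-aromatic 3H-indole stage, followed by hydrolytic loss of the C2 bromine. Decay of the product on silica or in light is a further concern.
- *Fallback.* It sets out from 8 and returns at 9, and it tempers the ring with a carbamate.
  1. Boc2O with catalytic DMAP in MeCN should give tert-butyl 2,6-dibromo-1H-indole-1-carboxylate F3.
  2. N-bromosuccinimide in DMF at room temperature should give tert-butyl 2,3,6-tribromo-1H-indole-1-carboxylate F4, which can be chromatographed and stored.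
  3. K2CO3 in MeOH at room temperature should remove the carbamate by acyl transfer to methoxide, which is easy because the tribromoindolide is a good leaving group. This releases 9 under non-acidic, non-reducing conditions.

## Further compounds

F0 | step 2 | none | none
F1 | step 4 | 2,6-dibromo-1H-indole-3-carbaldehyde | O=Cc1c(Br)[nH]c2cc(Br)ccc12
F2 | step 4 | 2,6-dibromo-1H-indole-3-carboxylic acid | OC(=O)c1c(Br)[nH]c2cc(Br)ccc12
F3 | step 5 | tert-butyl 2,6-dibromo-1H-indole-1-carboxylate | CC(C)(C)OC(=O)n1c(Br)cc2ccc(Br)cc12
F4 | step 5 | tert-butyl 2,3,6-tribromo-1H-indole-1-carboxylate | CC(C)(C)OC(=O)n1c(Br)c(Br)c2ccc(Br)cc12
A1 | alternative 1 | methyl [(5E)-6-bromohex-5-en-3-yn-1-yl](ethynyl)carbamate | COC(=O)N(C#C)CCC#C/C=C/Br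
A2 | alternative 1 | methyl 6-bromoindoline-1-carboxylate | COC(=O)N1CCc2ccc(Br)cc21
A3 | alternative 2 | N-[5-bromo-2-(bromoethynyl)phenyl]-4-methylbenzenesulfonamide | Cc1ccc(cc1)S(=O)(=O)Nc1cc(Br)ccc1C#CBr
A4 | alternative 2 | 2,3,6-tribromo-1-tosyl-1H-indole | Cc1ccc(cc1)S(=O)(=O)n1c(Br)c(Br)c2ccc(Br)cc12
A5 | alternative 3 | ethyl 2-[(5-bromo-2-formylphenyl)amino]-2-oxoacetate | CCOC(=O)C(=O)Nc1cc(Br)ccc1C=O
A6 | alternative 3 | ethyl 6-bromo-1H-indole-2-carboxylate | CCOC(=O)c1cc2ccc(Br)cc2[nH]1
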